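## Structural features

Salimabromide is a compact tetracycle. A benzene ring with ethyl between two bromine atoms (ring A) is fused to a six-membered carbocycle with a benzylic C(CH3)2 (ring B). Ring B shares the triad benzylic CH–CH(C=O)–C(CH3) with a cyclohept-2-enone (ring C). A γ-butyrolactone (ring D) bridges ring C from the O–CH carbon next to the ketone, over the benzylic CH, to the carboxyl-bearing CH.

Four stereocentres stand in a row around ring C: O–CH, benzylic CH, lactone α-CH and quaternary C(CH3). The last is bonded directly to the second fully substituted carbon, C(CH3)2. Ring D needs the oxygen of the O–CH carbon and the carboxyl carbon cis on ring C; ring B needs the aryl group and the C(CH3)2 carbon cis on ring C, on the face opposite the lactone.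

Fragile groups are the enone next to the lactone oxygen (a Michael acceptor in a strained bridged lactone), the two C–Br bonds (lost under reducing or metalating conditions) and the benzylic CH2 of the ethyl group (at risk in oxidations). The real difficulty is the quaternary C(CH3) of defined configuration, wedged between C(CH3)2 and the lactone α-CH inside a bridged seven-membered ring.

The key step exploits the unit O=C–CH(α)–C(CH3)–CH=CH of rings D and C. The α-CH–C(CH3) bond is the one formed when the enolate of an allylic ester undergoes a [3,3] shift, and the ring-C alkene is the alkene left behind.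

One geometric point needs correction. In a lactone the shift must run through a boat, and in a boat the alkene substituent cis to the carbinol carbon ends cis to the aryl group. The group that later closes ring B (isopropenyl) must therefore be the cis one, so the dienyl alkene of the lactone has to be (1Z), with methyl outside. The (1E)-diene would give the epimer at the quaternary carbon, whose isopropenyl group is trans to aryl and cannot close ring B.

## Logic of the disconnections

**28 ⇒ 27.** The two aryl C–Br bonds are cut. They are the groups least tolerant of organometallic, reducing and radical steps, and their positions (both ortho to ethyl) are the ones the alkyl substituents activate. All earlier chemistry becomes halogen-free. The forward step must brominate twice on a crowded ring without touching the enone.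

**27 ⇒ 26.** The ketone oxygen is removed, leaving CH2. This carbon is the only allylic CH2 of ring C, since the other allylic position is quaternary. The most reactive function of the target is thereby absent from all acid and base steps. The forward oxidation must prefer this allylic CH2 over the benzylic CH2 of the ethyl group.

**26 ⇒ 23.** The aryl–C(CH3)2 bond of ring B and the acyl–O bond of ring D are cut. Both close under acid from groups already held cis on ring C: an isopropenyl group next to the aryl group, and a silyloxy group cis to the carboxyl group. The gain is a monocyclic cycloheptene acid. The forward step needs the tertiary cation to be captured by the ring position para to ethyl faster than it rearranges.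

**23 ⇒ 20 (key).** The bond between the carboxyl-bearing CH and the quaternary carbon is cut and the carboxyl oxygen is reconnected to the alkene carbon three atoms away. The carbocycle becomes a seven-membered lactone whose three stereocentres are separated by CH2 groups and can be set one at a time in an open chain. The forward step needs the ketene acetal of the lactone, the (1Z)-dienyl group on the carbinol carbon, and that carbon cis to the aryl-bearing carbon.

**20 ⇒ 18 ⇒ 17.** The lactone acyl–O bond is cut to the hydroxy acid, and that to its ethyl ester. The silyl ether on the other oxygen is essential, because a free hydroxyl there would close the five-membered lactone instead. The forward step is a seven-ring lactonisation at high dilution.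

**17 ⇒ 16 + 7.** The bond between the carbinol carbon and the dienyl carbon is cut. This is the convergent point: the (Z)-dienyl unit arrives complete and the carbinol centre is made last, next to nothing that can epimerise. The forward step must keep the alkene geometry, tolerate the ester and control the aldehyde face.

**16 ⇒ 14.** The aldehyde is traced to a terminal alkene, which carries the two-carbon spacer through the rhodium step as an inert group.

**14 ⇒ 12 + 13.** The aryl–C bond β to the ester is cut. The silyl ether is installed before the aryl group, so that neither a γ-hydroxy ester (which would lactonise) nor an α-aryl aldehyde (which would racemise) appears. The forward step must place aryl on the enoate face that gives the syn aryl/silyloxy relation.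

**12 ⇒ 11 ⇒ 8 + 9.** The O–Si bond, then the bond between the carbinol carbon and the allyl CH2, are cut. An achiral four-carbon aldehyde ester and an allyl donor remain. The forward step needs 1,2-addition and enantiocontrol.

**7 ⇒ 6 ⇒ 3 + 4; 3 ⇒ 1.** The C–I bond is traced to C–B, the alkenyl–alkenyl bond to a C–Br bond, and the bromoalkenyl boronate to an alkyne. Syn addition of B–Br across the alkyne fixes the geometry once; every later substitution must proceed with retention.

## Other disconnections considered

**Alternative 1:** One ring-C carbon is removed: the enone α-carbon is excised, leading back to the bridged cyclohexanone lactone A2. Forward, Me3SiCHN2 with catalytic Sc(OTf)3 adds to the ketone and the CH2 next to the quaternary carbon migrates, giving the ring-enlarged trimethylsilyl enol ether A1. Dehydrogenation of A1 would then give the enone.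
- In favour: two C–C bonds form in one mild step. The ketone oxygen is already in place, so no allylic C–H oxidation is needed. The aryl bromides are tolerated and can be carried from early material. On these two points (oxygen placement, timing of bromination) it is the better plan.
- Against: the step creates no stereocentre and none of the hard bonds. A2 must already contain rings B and D, the vicinal quaternary carbons and all four stereocentres in a bicyclo[3.2.1] lactone. Migration of the O–CH carbon, double homologation and epoxide formation are the usual side paths of diazoalkane expansions.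
- Comparison: structurally it is an endgame move, where the chosen plan is a skeleton-building move. Mechanistically it is a Lewis-acid 1,2-shift against a pericyclic shift with chirality transfer. In step economy its key step adds one carbon, while the chosen key step delivers a ring, a bond between hindered carbons and two stereocentres.

**Alternative 2:** The lactone carbonyl is cut out as carbon monoxide. Pd(PPh3)4 inserts into the vinyl bromide of A4, CO inserts, and the neighbouring allylic alcohol captures the acyl palladium to give the butenolide A3. Ring C would follow by metathesis of the vinyl and allyl groups.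
- In favour: the key step is robust and convergent, uses CO as the one-carbon unit, and closes ring D early. Only two stereocentres (quaternary carbon and carbinol) are needed before it. In reliability of the key step itself it is the equal or the better of the chosen plan.
- Against: A3 holds a tetrasubstituted, aryl-conjugated C=C whose reduction must create the benzylic and α-CH centres together on the correct face. Ring C cannot be closed before that reduction, because the butenolide alkene would sit at a bridgehead of a bicyclo[4.2.1] system (trans within the seven-membered ring). The reduction must also spare two terminal alkenes. The ring-C alkene then arises one position away from where the enone needs it.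
- Comparison: structurally it defers two of the four stereocentres to a difficult reduction, whereas the chosen plan sets them in the C–C bond-forming event. Mechanistically it is a metal-mediated acylation against a pericyclic shift. In step economy it is shorter to its key intermediate but longer afterwards.

**Alternative 3:** The bond between the two quaternary carbons is cut. SnCl4 ionises the tertiary benzylic alcohol A6, and the cation is captured by the substituted terminus of the (E)-allylsilane to give tetralin A5 with vinyl and methyl on the new quaternary carbon.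
- In favour: the most congested bond of the molecule and ring B are made in one step with a regiodefined terminator. The cumyl cation has no competing arene-alkylation problem, and the quaternary centre is relayed from the neighbouring ester-bearing CH. For the vicinal quaternary bond it is the more direct plan.
- Against: joining a tertiary cation to a trisubstituted alkene carbon is sterically severe. Loss of a proton from the cation to the α-methylstyrene, and protodesilylation, compete. Ring C, ring D and the enone are still to be built from the vinyl, ester and pivalate groups, with one more carbon to add.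
- Comparison: structurally it solves ring B and the quaternary centre first and leaves the seven-membered ring for later; the chosen plan does the reverse and closes ring B by a simpler cation–arene step. Mechanistically both rely on a tertiary cation, but here its capture decides a stereocentre. In step economy the chosen plan needs fewer operations after its key step.

Key step: step 11

Assumption: the senses of induction of (R)-BINOL (step 4) and (R)-BINAP (step 6) are taken from the closest substrate classes; where a sense is the opposite, the antipodal ligand is meant. The hand of the oxazoline sulfonamide ligand (step 8) is not assigned in advance.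

## Route

Step 1
Reactants: 1 propyne
Product: 3 (Z)-2-(2-bromoprop-1-en-1-yl)-4,4,5,5-tetramethyl-1,3,2-dioxaborolane, via alkenyldibromoborane 2 (not isolated)
Conditions: BBr3, CH2Cl2, −78 °C; then pinacol, −78 → 23 °C
Reagents that add atoms: boron tribromide, BrB(Br)Br; pinacol, CC(C)(O)C(C)(C)O
Why: Haloboration: BBr3 adds syn across the terminal alkyne with boron on the terminal carbon, so bromine and boron end cis; exchange of the B–Br bonds for the pinacol ester gives a handleable (Z)-bromoalkenyl boronate.

Step 2
Reactants: 3 (Z)-2-(2-bromoprop-1-en-1-yl)-4,4,5,5-tetramethyl-1,3,2-dioxaborolane; 4 isopropenylmagnesium bromide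
Product: 6 (Z)-2-(2,3-dimethylbuta-1,3-dien-1-yl)-4,4,5,5-tetramethyl-1,3,2-dioxaborolane, via isopropenylzinc bromide 5 (not isolated)
Conditions: 4, ZnBr2, THF, 0 °C; then 3, Pd(PtBu3)2 (2 mol%), 23 °C
Reagents that add atoms: none
Why: Negishi coupling: zerovalent palladium inserts into the C–Br bond with retention and the alkenylzinc transfers isopropenyl, while the pinacol boronate is inert to the organozinc without base; isopropenyl therefore ends cis to boron.

Step 3
Reactants: 6 (Z)-2-(2,3-dimethylbuta-1,3-dien-1-yl)-4,4,5,5-tetramethyl-1,3,2-dioxaborolane
Product: 7 (1Z)-1-iodo-2,3-dimethylbuta-1,3-diene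
Conditions: NaOH (3 M aq.), THF, 0 °C; then I2, 0 °C, dark
Reagents that add atoms: iodine, I-I
Why: Iododeboronation of the hydroxide ate complex of an alkenyl boronate proceeds with retention, placing iodine cis to isopropenyl; the volatile, light-sensitive iodide should be kept in solution and used at once.

Step 4
Reactants: 8 ethyl (2E)-4-oxobut-2-enoate; 9 allyltributylstannane
Product: 11 ethyl (2E,4R)-4-hydroxyhepta-2,6-dienoate, via tributylstannyl ether 10 (not isolated)
Conditions: (R)-BINOL (10 mol%), Ti(OiPr)4 (10 mol%), 4 Å MS, CH2Cl2, −20 °C; aq. NaHCO3
Reagents that add atoms: none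
Why: Keck allylation: the BINOL–titanium Lewis acid activates the aldehyde and the allylstannane adds 1,2 through an open transition state; the (R)-ligand should deliver allyl to the Re face and set the (4R) carbinol, the future O–CH carbon of ring D.

Step 5
Reactants: 11 ethyl (2E,4R)-4-hydroxyhepta-2,6-dienoate
Product: 12 ethyl (2E,4R)-4-[(tert-butyldimethylsilyl)oxy]hepta-2,6-dienoate
Conditions: TBSCl, imidazole, DMF, 23 °C
Reagents that add atoms: tert-butyldimethylsilyl chloride, CC(C)(C)[Si](C)(C)Cl
Why: Standard silylation of a secondary alcohol; the silyl ether blocks γ-lactonisation once the enoate is saturated and carries this oxygen to the final lactonisation.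

Step 6
Reactants: 12 ethyl (2E,4R)-4-[(tert-butyldimethylsilyl)oxy]hepta-2,6-dienoate; 13 3-ethylphenylboronic acid
Product: 14 ethyl (3S,4R)-4-[(tert-butyldimethylsilyl)oxy]-3-(3-ethylphenyl)hept-6-enoate
Conditions: 13 (3 equiv), [Rh(acac)(C2H4)2] (3 mol%), (R)-BINAP (3.3 mol%), dioxane/H2O 10:1, 100 °C
Reagents that add atoms: none
Why: Hayashi–Miyaura conjugate addition: the aryl–rhodium species adds across the enoate and water protonates the rhodium enolate; (R)-BINAP should direct aryl to the Re face of C3, giving the (3S) centre with aryl and silyloxy syn in the extended chain, the existing centre acting only as a secondary influence.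

Step 7
Reactants: 14 ethyl (3S,4R)-4-[(tert-butyldimethylsilyl)oxy]-3-(3-ethylphenyl)hept-6-enoate
Product: 16 ethyl (3S,4R)-4-[(tert-butyldimethylsilyl)oxy]-3-(3-ethylphenyl)-6-oxohexanoate, via secondary ozonide 15 (not isolated)
Conditions: O3, CH2Cl2, −78 °C; then PPh3, −78 → 23 °C
Reagents that add atoms: ozone, [O-][O+]=O
Why: Ozonolysis of the only alkene and reduction of the ozonide by PPh3 to the aldehyde; the dialkylbenzene, ester and silyl ether are inert at −78 °C if ozone is stopped at the end point.

Step 8
Reactants: 16 ethyl (3S,4R)-4-[(tert-butyldimethylsilyl)oxy]-3-(3-ethylphenyl)-6-oxohexanoate; 7 (1Z)-1-iodo-2,3-dimethylbuta-1,3-diene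
Product: 17 ethyl (3S,4R,6S,7Z)-4-[(tert-butyldimethylsilyl)oxy]-3-(3-ethylphenyl)-6-hydroxy-8,9-dimethyldeca-7,9-dienoate
Conditions: CrCl2 (4 equiv), NiCl2 (2 mol%), N-[2-(4-isopropyl-4,5-dihydro-1,3-oxazol-2-yl)-6-methylphenyl]methanesulfonamide (the enantiomer that delivers the 6S carbinol), Et3N, THF, 23 °C
Reagents that add atoms: none
Why: Nozaki–Hiyama–Kishi coupling: nickel inserts into the C–I bond with retention and the alkenyl group passes to trivalent chromium, which adds only to the aldehyde, so the ester survives and the (Z) geometry is kept; the chiral sulfonamide on chromium should direct addition to the Re face and set the (6S) carbinol, 1,3-syn to the silyloxy group.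

Step 9
Reactants: 17 ethyl (3S,4R,6S,7Z)-4-[(tert-butyldimethylsilyl)oxy]-3-(3-ethylphenyl)-6-hydroxy-8,9-dimethyldeca-7,9-dienoate
Product: 18 (3S,4R,6S,7Z)-4-[(tert-butyldimethylsilyl)oxy]-3-(3-ethylphenyl)-6-hydroxy-8,9-dimethyldeca-7,9-dienoic acid
Conditions: LiOH, THF/MeOH/H2O, 0 → 23 °C; then 0.5 M HCl to pH 4, 0 °C
Reagents that add atoms: lithium hydroxide, [Li+].[OH-]
Why: Saponification of the ethyl ester; the secondary silyl ether and the dienyl carbinol tolerate LiOH, and the acidification is kept cold and mild so that the allylic alcohol does not ionise.

Step 10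
Reactants: 18 (3S,4R,6S,7Z)-4-[(tert-butyldimethylsilyl)oxy]-3-(3-ethylphenyl)-6-hydroxy-8,9-dimethyldeca-7,9-dienoic acid
Product: 20 (4S,5R,7S)-5-[(tert-butyldimethylsilyl)oxy]-7-[(1Z)-2,3-dimethylbuta-1,3-dien-1-yl]-4-(3-ethylphenyl)oxepan-2-one, via mixed anhydride 19 (not isolated)
Conditions: 2,4,6-Cl3C6H2COCl, Et3N, THF, 23 °C; then DMAP, toluene (2 mM), 80 °C
Reagents that add atoms: none
Why: Yamaguchi lactonisation: the mixed anhydride is transferred to DMAP and captured by the secondary allylic hydroxyl at high dilution, closing the seven-membered lactone without touching a stereocentre; the dienyl group ends cis to aryl and trans to silyloxy.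

Step 11
Reactants: 20 (4S,5R,7S)-5-[(tert-butyldimethylsilyl)oxy]-7-[(1Z)-2,3-dimethylbuta-1,3-dien-1-yl]-4-(3-ethylphenyl)oxepan-2-one
Product: 23 (1R,2R,6R,7S)-6-[(tert-butyldimethylsilyl)oxy]-7-(3-ethylphenyl)-2-methyl-2-(prop-1-en-2-yl)cyclohept-3-ene-1-carboxylic acid, via silyl ketene acetal 21 (not isolated), via trimethylsilyl ester 22 (not isolated)
Conditions: LiN(i-Pr)2, Me3SiCl, THF, −78 °C; then toluene, 90 °C; then aq. citric acid, THF, 23 °C
Reagents that add atoms: none
Why: LiN(i-Pr)2 with Me3SiCl traps the lactone enolate as the ring-held silyl ketene acetal 21, which undergoes a concerted suprafacial [3,3] shift, the Ireland–Claisen rearrangement of an alkenyl-lactone ketene acetal known to give cycloalkene carboxylic acids. Ring C closes by pericyclic bonding of the ketene-acetal carbon to the distal alkene carbon as the O–C(carbinol) bond breaks, so the carbocycle keeps C3–C7 of the lactone, gains the two alkene carbons and expels C2 and O1 as the carboxyl group. Because C3 and C7 are tied by the three-carbon tether, only a boat array is possible, and it leaves the cis ring alkene. The α-CH centre follows from the carbinol configuration: the dienyl group lies on the aryl face, the new bond forms on that face, and the carboxyl group ends trans to aryl and cis to silyloxy. The quaternary centre follows from the (Z)-alkene: in the boat the substituent cis to the carbinol carbon (isopropenyl) is eclipsed with the C3–C4 ring bond and ends cis to aryl, methyl cis to carboxyl. The step needs clean transfer without ionisation of the dienylic C–O bond or [1,5]-hydrogen shift in the cis-diene; the neutral silyl ketene acetal, a moderate temperature and the twisted, flat isopropenyl group in the inside position are relied on for this.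

Step 12
Reactants: 23 (1R,2R,6R,7S)-6-[(tert-butyldimethylsilyl)oxy]-7-(3-ethylphenyl)-2-methyl-2-(prop-1-en-2-yl)cyclohept-3-ene-1-carboxylic acid
Product: 26 didebromo-deoxosalimabromide (target skeleton with H in place of both Br and CH2 in place of the ketone C=O), via tetralin silyl ether acid 24 (not isolated), via hydroxy acid 25 (not isolated)
Conditions: CF3SO3H (2 equiv), CH2Cl2, −40 → 0 °C; then aq. HF (48%), MeCN, 23 → 45 °C
Reagents that add atoms: none
Why: Cation–arene cyclisation (Friedel–Crafts alkylation): protonation of the 1,1-disubstituted alkene gives a tertiary cation that is attacked by the ring position para to ethyl and ortho to the ring-C attachment, closing ring B as a six-membered ring on the face fixed by the cis aryl/isopropenyl relation. Aqueous HF then removes the silyl group and the cis hydroxy acid lactonises under acid to ring D; no stereocentre is created.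

Step 13
Reactants: 26 didebromo-deoxosalimabromide
Product: 27 didebromosalimabromide (target with H in place of both Br)
Conditions: Rh2(cap)4 (1 mol%), t-BuOOH (70% aq., 5 equiv), K2CO3, CH2Cl2, 23 °C
Reagents that add atoms: tert-butyl hydroperoxide, CC(C)(C)OO
Why: Allylic oxidation by tert-butylperoxy radicals: hydrogen abstraction at the single allylic CH2, peroxide formation at the less hindered allyl terminus and collapse to the enone. The other allylic position is quaternary, and the mild conditions are chosen to spare the benzylic CH2 of the ethyl group.

Step 14
Reactants: 27 didebromosalimabromide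
Product: 28 salimabromide
Conditions: Br2 (2.3 equiv), AgOCOCF3 (2.5 equiv), CF3CO2H, 0 → 23 °C
Reagents that add atoms: bromine, BrBr
Why: Electrophilic aromatic bromination with silver-activated Br2: the two positions ortho to ethyl carry the combined ortho/para activation of the alkyl groups, while the remaining CH is activated once and is flanked by C(CH3)2. The enone alkene is electron-poor, and the only α-CH of the ketone sits at a bridgehead.

## Compound list

1 | propyne | CC#C | starting material
2 | (Z)-dibromo(2-bromoprop-1-en-1-yl)borane | C/C(Br)=C/B(Br)Br | intermediate (not isolated)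
3 | (Z)-2-(2-bromoprop-1-en-1-yl)-4,4,5,5-tetramethyl-1,3,2-dioxaborolane | C/C(Br)=C/B1OC(C)(C)C(C)(C)O1 | intermediate
4 | isopropenylmagnesium bromide | CC(=C)[Mg]Br | starting material
5 | isopropenylzinc bromide | CC(=C)[Zn]Br | intermediate (not isolated)
6 | (Z)-2-(2,3-dimethylbuta-1,3-dien-1-yl)-4,4,5,5-tetramethyl-1,3,2-dioxaborolane (isopropenyl cis to boron) | C/C(=C/B1OC(C)(C)C(C)(C)O1)C(C)=C | intermediate
7 | (1Z)-1-iodo-2,3-dimethylbuta-1,3-diene (iodine cis to isopropenyl) | C/C(=C/I)C(C)=C | intermediate
8 | ethyl (2E)-4-oxobut-2-enoate | CCOC(=O)/C=C/C=O | starting material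
9 | allyltributylstannane | C=CC[Sn](CCCC)(CCCC)CCCC | starting material
10 | ethyl (2E,4R)-4-[(tributylstannyl)oxy]hepta-2,6-dienoate | CCOC(=O)/C=C/[C@H](O[Sn](CCCC)(CCCC)CCCC)CC=C | intermediate (not isolated)
11 | ethyl (2E,4R)-4-hydroxyhepta-2,6-dienoate | CCOC(=O)/C=C/[C@H](O)CC=C | intermediate
12 | ethyl (2E,4R)-4-[(tert-butyldimethylsilyl)oxy]hepta-2,6-dienoate | CCOC(=O)/C=C/[C@H](O[Si](C)(C)C(C)(C)C)CC=C | intermediate
13 | 3-ethylphenylboronic acid | CCc1cccc(c1)B(O)O | starting material
14 | ethyl (3S,4R)-4-[(tert-butyldimethylsilyl)oxy]-3-(3-ethylphenyl)hept-6-enoate | CCOC(=O)C[C@@H](c1cccc(CC)c1)[C@H](O[Si](C)(C)C(C)(C)C)CC=C | intermediate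
15 | ethyl (3S,4R)-4-[(tert-butyldimethylsilyl)oxy]-3-(3-ethylphenyl)-5-(1,2,4-trioxolan-3-yl)pentanoate (both epimers at the trioxolane carbon) | CCOC(=O)C[C@@H](c1cccc(CC)c1)[C@H](O[Si](C)(C)C(C)(C)C)CC1OCOO1 | intermediate (not isolated)
16 | ethyl (3S,4R)-4-[(tert-butyldimethylsilyl)oxy]-3-(3-ethylphenyl)-6-oxohexanoate | CCOC(=O)C[C@@H](c1cccc(CC)c1)[C@H](O[Si](C)(C)C(C)(C)C)CC=O | intermediate
17 | ethyl (3S,4R,6S,7Z)-4-[(tert-butyldimethylsilyl)oxy]-3-(3-ethylphenyl)-6-hydroxy-8,9-dimethyldeca-7,9-dienoate | CCOC(=O)C[C@@H](c1cccc(CC)c1)[C@H](O[Si](C)(C)C(C)(C)C)C[C@H](O)/C=C(/C)C(C)=C | intermediate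
18 | (3S,4R,6S,7Z)-4-[(tert-butyldimethylsilyl)oxy]-3-(3-ethylphenyl)-6-hydroxy-8,9-dimethyldeca-7,9-dienoic acid | OC(=O)C[C@@H](c1cccc(CC)c1)[C@H](O[Si](C)(C)C(C)(C)C)C[C@H](O)/C=C(/C)C(C)=C | intermediate
19 | mixed anhydride of 18 with 2,4,6-trichlorobenzoic acid | O=C(OC(=O)C[C@@H](c1cccc(CC)c1)[C@H](O[Si](C)(C)C(C)(C)C)C[C@H](O)/C=C(/C)C(C)=C)c1c(Cl)cc(Cl)cc1Cl | intermediate (not isolated)
20 | (4S,5R,7S)-5-[(tert-butyldimethylsilyl)oxy]-7-[(1Z)-2,3-dimethylbuta-1,3-dien-1-yl]-4-(3-ethylphenyl)oxepan-2-one | CCc1cccc(c1)[C@@H]1CC(=O)O[C@H](/C=C(/C)C(C)=C)C[C@H]1O[Si](C)(C)C(C)(C)C | intermediate (precursor of the key step)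
21 | (4S,5R,7S)-5-[(tert-butyldimethylsilyl)oxy]-7-[(1Z)-2,3-dimethylbuta-1,3-dien-1-yl]-4-(3-ethylphenyl)-2-[(trimethylsilyl)oxy]-4,5,6,7-tetrahydrooxepine | CCc1cccc(c1)[C@@H]1C=C(O[Si](C)(C)C)O[C@H](/C=C(/C)C(C)=C)C[C@H]1O[Si](C)(C)C(C)(C)C | intermediate (not isolated)
22 | trimethylsilyl ester of 23 | CCc1cccc(c1)[C@H]1[C@H](O[Si](C)(C)C(C)(C)C)CC=C[C@@](C)(C(C)=C)[C@@H]1C(=O)O[Si](C)(C)C | intermediate (not isolated)
23 | (1R,2R,6R,7S)-6-[(tert-butyldimethylsilyl)oxy]-7-(3-ethylphenyl)-2-methyl-2-(prop-1-en-2-yl)cyclohept-3-ene-1-carboxylic acid (cis ring alkene) | CCc1cccc(c1)[C@H]1[C@H](O[Si](C)(C)C(C)(C)C)CC=C[C@@](C)(C(C)=C)[C@@H]1C(=O)O | intermediate (product of the key step)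
24 | acid 23 after ring-B closure: the former isopropenyl carbon, now C(CH3)2, bonded to the aryl carbon para to ethyl; stereocentres as in 23 | CCc1ccc2c(c1)[C@H]3[C@H](O[Si](C)(C)C(C)(C)C)CC=C[C@@](C)(C2(C)C)[C@@H]3C(=O)O | intermediate (not isolated)
25 | hydroxy acid from 24 (OH in place of the silyloxy group, cis to CO2H) | CCc1ccc2c(c1)[C@H]3[C@H](O)CC=C[C@@](C)(C2(C)C)[C@@H]3C(=O)O | intermediate (not isolated)
26 | didebromo-deoxosalimabromide (rings A–D of the target; CH2 in place of C=O, H in place of both Br; configuration of the target) | CCc1ccc2c(c1)[C@H]1[C@@H]3OC(=O)[C@H]1[C@@](C)(C=CC3)C2(C)C | intermediate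
27 | didebromosalimabromide | CCc1ccc2c(c1)[C@H]1[C@@H]3OC(=O)[C@H]1[C@@](C)(C=CC3=O)C2(C)C | intermediate
28 | salimabromide | CCc1c(Br)cc2c(c1Br)[C@H]1[C@@H]3OC(=O)[C@H]1[C@@](C)(C=CC3=O)C2(C)C | target

## Step count and least certain steps

Total: 14 steps. Longest linear sequence: 11 steps (8 to 28, steps 4–14); the diene branch (steps 1–3) joins at step 8.

**Step 11 (key step).** The boat places isopropenyl inside, eclipsed with the ring bond and close to the ring CH2 next to the carbinol carbon, so the shift may be slow. A [1,5]-hydrogen shift of the cis-diene, or ionisation and elimination at the dienylic C–O bond, could then take over.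

**Step 6.** Facial selectivity may be poor if the silyloxy-bearing centre opposes the ligand, since the required product is the syn isomer.
Fallback: set out from 11. Oxidative Heck β-arylation with 13 (Pd(OAc)2, 2,9-dimethyl-1,10-phenanthroline, O2), with loss of ethanol in the same flask, should give (5R)-4-(3-ethylphenyl)-5-(prop-2-en-1-yl)furan-2(5H)-one F1. Conjugate reduction with [(Ph3P)CuH]6 delivers hydride anti to the allyl group and gives the cis lactone (4S,5R)-4-(3-ethylphenyl)-5-(prop-2-en-1-yl)oxolan-2-one F2. KOH opens F2 to potassium (3S,4R)-3-(3-ethylphenyl)-4-hydroxyhept-6-enoate F3. Alkylation with EtI in DMF gives ethyl (3S,4R)-3-(3-ethylphenyl)-4-hydroxyhept-6-enoate F4, and immediate silylation (TBSOTf, 2,6-lutidine) rejoins the route at 14. Here the ring, not a catalyst, fixes the syn relation.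

**Step 8.** Loss of facial control at the new carbinol is possible, because 1,3-induction from a β-silyloxy group is weak and the ligand effect on a hindered dienyl chromium species is uncertain.
Fallback: set out from 16 and 7. Coupling without ligand (CrCl2, NiCl2, DMSO) gives 17 together with its (6R)-epimer F5. Dess–Martin oxidation of the mixture gives ethyl (3S,4R,7Z)-4-[(tert-butyldimethylsilyl)oxy]-3-(3-ethylphenyl)-8,9-dimethyl-6-oxodeca-7,9-dienoate F6. Reduction with (R)-2-methyl-CBS-oxazaborolidine and catecholborane at −78 °C, with the dienyl group as the large substituent, should return 17. The dienone must be kept cold and neutral so that the (Z)-alkene does not isomerise.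

**Step 12.** A 1,2-methyl shift of the tertiary cation to an allylic cation, or capture of the cation by the free carboxyl group, may outrun arene attack.
Fallback: set out from 23. Bu4NF gives (1R,2R,6R,7S)-7-(3-ethylphenyl)-6-hydroxy-2-methyl-2-(prop-1-en-2-yl)cyclohept-3-ene-1-carboxylic acid F7. Lactonisation (EDC·HCl, DMAP) gives the bridged lactone F8, in which the carboxyl group is tied up. Radical hydroarylation by metal-hydride hydrogen atom transfer (Co(salen), N-fluoro-2,4,6-trimethylpyridinium tetrafluoroborate, PhSiH3) then closes ring B through the tertiary radical, which does not undergo methyl shifts, and rejoins the route at 26.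

**Step 13.** Hydrogen abstraction at the benzylic CH2 of the ethyl group, or oxygen delivery to the hindered allyl terminus, would erode chemo- and regioselectivity.
Fallback: set out from 26. SeO2 with t-BuOOH in CH2Cl2 acts only on the alkene through an ene reaction and [2,3] shift, and gives the allylic alcohol F9 (deoxo compound 26 carrying OH on the former allylic CH2) with the alkene in place. Dess–Martin oxidation of F9 rejoins the route at 27.

## Further compounds

F1 | step 6 | (5R)-4-(3-ethylphenyl)-5-(prop-2-en-1-yl)furan-2(5H)-one | CCc1cccc(c1)C1=CC(=O)O[C@@H]1CC=C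
F2 | step 6 | (4S,5R)-4-(3-ethylphenyl)-5-(prop-2-en-1-yl)oxolan-2-one | CCc1cccc(c1)[C@@H]1CC(=O)O[C@@H]1CC=C
F3 | step 6 | potassium (3S,4R)-3-(3-ethylphenyl)-4-hydroxyhept-6-enoate | [K+].[O-]C(=O)C[C@@H](c1cccc(CC)c1)[C@H](O)CC=C
F4 | step 6 | ethyl (3S,4R)-3-(3-ethylphenyl)-4-hydroxyhept-6-enoate | CCOC(=O)C[C@@H](c1cccc(CC)c1)[C@H](O)CC=C
F5 | step 8 | ethyl (3S,4R,6R,7Z)-4-[(tert-butyldimethylsilyl)oxy]-3-(3-ethylphenyl)-6-hydroxy-8,9-dimethyldeca-7,9-dienoate | CCOC(=O)C[C@@H](c1cccc(CC)c1)[C@H](O[Si](C)(C)C(C)(C)C)C[C@@H](O)/C=C(/C)C(C)=C
F6 | step 8 | ethyl (3S,4R,7Z)-4-[(tert-butyldimethylsilyl)oxy]-3-(3-ethylphenyl)-8,9-dimethyl-6-oxodeca-7,9-dienoate | CCOC(=O)C[C@@H](c1cccc(CC)c1)[C@H](O[Si](C)(C)C(C)(C)C)CC(=O)/C=C(/C)C(C)=C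
F7 | step 12 | (1R,2R,6R,7S)-7-(3-ethylphenyl)-6-hydroxy-2-methyl-2-(prop-1-en-2-yl)cyclohept-3-ene-1-carboxylic acid | CCc1cccc(c1)[C@H]1[C@H](O)CC=C[C@@](C)(C(C)=C)[C@@H]1C(=O)O
F8 | step 12 | bridged γ-lactone of F7 (rings C and D of the target skeleton with 3-ethylphenyl and isopropenyl groups, ring B open) | CCc1cccc(c1)[C@H]1[C@@H]2OC(=O)[C@H]1[C@@](C)(C=CC2)C(C)=C
F9 | step 13 | allylic alcohol of 26 (OH on the former allylic CH2, both epimers at that carbon) | CCc1ccc2c(c1)[C@H]1[C@@H]3OC(=O)[C@H]1[C@@](C)(C=CC3O)C2(C)C
A1 | alternative 1 | trimethylsilyl enol ether of dihydrosalimabromide | CCc1c(Br)cc2c(c1Br)[C@H]1[C@@H]3OC(=O)[C@H]1[C@@](C)(CC=C3O[Si](C)(C)C)C2(C)C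
A2 | alternative 1 | bridged cyclohexanone lactone (ring C six-membered, one CH2 between ketone and quaternary carbon) | CCc1c(Br)cc2c(c1Br)[C@H]1[C@@H]3OC(=O)[C@H]1[C@@](C)(CC3=O)C2(C)C
A3 | alternative 2 | tricyclic butenolide with vinyl on the O–CH carbon and allyl on the quaternary carbon | CCc1ccc2c(c1)C1=C(C(=O)O[C@@H]1C=C)[C@@](C)(CC=C)C2(C)C
A4 | alternative 2 | vinyl bromide of the dihydronaphthalene with the allylic alcohol on the benzylic alkene carbon | CCc1ccc2c(c1)C([C@H](O)C=C)=C(Br)[C@@](C)(CC=C)C2(C)C
A5 | alternative 3 | tetralin with vinyl and methyl on the new quaternary carbon, methyl ester and pivaloyloxymethyl groups | CCc1ccc2c(c1)[C@@H](COC(=O)C(C)(C)C)[C@@H](C(=O)OC)[C@@](C)(C=C)C2(C)C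
A6 | alternative 3 | tertiary benzylic alcohol with the tethered (E)-allylsilane | CCc1ccc(C(C)(C)O)c(c1)[C@@H](COC(=O)C(C)(C)C)[C@@H](C(=O)OC)/C(C)=C/C[Si](C)(C)C
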